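J, the catalyst, comes out of step 1 unchanged but pairs off into J2 by step 3, so write the balance of J, with J2 counted, before you choose among these set-ups.

| setting | midnight | noon | autumn | spring |
|---|---|---|---|---|
| G | 0.20 M | 0.20 M | 0.20 M | 0.20 M (fed, over 0.800 min) |
| J | 1.5 mol% | 1.5 mol% | 1.5 mol% | 1.5 mol% |
| time | 1.0 min |  |  | 1.0 min |
| remark | everything together in a closed stirred flask, run for 1.0 min | a single well-mixed tank run continuously and read at steady state, 5.00 min in it on average | one stirred flow tank at steady state, fed with the mixture as stated, mean residence time 1.0 min | all but G at the start; G goes in evenly over 0.800 min, the run ends at 1.0 min |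

    G + J → J + E (k1 = 22.9 M⁻¹ s⁻¹)
    G → L (k2 = 0.0278 s⁻¹)
    J + J ⇌ J2 (K3 = 21400 M⁻¹, k3 = 40.3 M⁻¹ s⁻¹)

1. the set-up with the highest share of E in all that became E or L, at the outlet or at the end ("none" if the first two lie within 2 percentage points) (midnight / noon / autumn / spring / none)
2. share of E in all that became E or L, at the outlet or at the end, midnight
3. share of E in all that became E or L, at the outlet or at the end, noon
4. share of E in all that became E or L, at the outlet or at the end, autumn
5. share of E in all that became E or L, at the outlet or at the end, spring

- where a step has two of a species, its rate is k times that concentration squared, and two are used at each turn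
- the stated concentrations are those of everything mixed, before any reaction; amounts are the same in each set-up
- the feed brings no volume worth counting
- run time (midnight): 1.0 min

J stands at 0.00300 M, and G is consumed by two steps that are both first order in G. G therefore cancels from their ratio, and the momentary selectivity is c(J)/(c(J)+B). B, the break-even level of free J, is 0.00121 M: the rate constant of G → L divided by that of the catalytic step, the c(J) at which the two steps take G equally fast.

Which numbers must you know well? The two rate constants of G act through B. Where c(J) equals B the share is 50.0 %, and with B larger by a factor 2 it is 33.3 %, so they matter directly. The forward constant of dimerisation matters as much: its half-life on J as charged, 4.14 s, is shorter than 10.4 s, the mean life of G with J as charged, so c(J) falls while G is still there. K3 you may know loosely for the midnight flask, since the back step's time, 8.85 min, is longer than the run.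

Now my numbers. Each flow tank holds c(J) steady, so the formula applies directly. Counting J plus twice the dimer J2 as 0.00300 M, with the dimer leaving by back step and outflow, gives c(J) = 4.09 × 10⁻⁴ M and a share of 25.2 % in the noon tank, and 7.24 × 10⁻⁴ M and 37.4 % in the autumn tank. For the midnight flask I take c(J) from forward decay at the mean life of G, 8.56 × 10⁻⁴ M, which gives 41.3 %. For the spring flask I take it at mid-dose, 4.41 × 10⁻⁴ M, which gives 26.6 %. So I commit to midnight, higher than the others.

The forecast also named midnight, with 43.6 % there against my 41.3 %, and 25.2 %, 37.4 % and 26.7 % for noon, autumn and spring, saying of its flow tanks: “the J balance gives a share independent of G”. The simulation gives midnight as best, with 43.7 %, then 25.2 % for noon, 37.4 % for autumn and 26.7 % for spring.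

Read through B, the midnight share stands for an effective free J of 9.42 × 10⁻⁴ M, lower than the 0.00300 M charged. In the noon tank the main reason for the low share is the path from 2 J to J2: with that path struck out, both ways, the share there rises from 25.2 % to 71.2 %. B with c(J) at the charged value gives 71.3 %, and the same strike in the midnight flask gives 71.2 %.

The numbers of this flask were drawn at random within sensible limits; the run is a simulation.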